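**Retrosynthetic overview**

1. The side chain has an (E)-C6'=C7' trisubstituted olefin lying γ,δ to C10'. With C10' as a ketone and C11' already oxygenated, C6'–C10' is the product pattern of a decarboxylative Claisen (Carroll) rearrangement. C8'–C9' is therefore cut back to a C6' allylic β-keto ester carrying a C7' isopropenyl group.
2. After the key step, a catalyst-controlled reduction of the C10' ketone (between C9'H2 and the quaternary C11') sets (10'S). Acid then frees the C6 and C8 phenols and the C11' hydroxyl.
3. The β-keto ester comes from the C6' alcohol and an acyl Meldrum's acid made from 2-hydroxyisobutyric acid.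
4. C1'–C2' and the (E)-C2'=C3' olefin come from a nickel-catalysed coupling of the C5 chloromethyl isochromanone with the alkenylalane obtained by methylalumination of silylated 2-methylhept-1-en-6-yn-3-ol (from pent-4-yn-1-ol).
5. Rings: the benzene ring is bought (5-bromoresorcinol). The lactone ring is the only ring made; it is closed early by carbonylative lactonisation after opening of (R)-propylene oxide (C3). No ring is formed later.

Key step: step 16

Remark on the chemistry: the C6' carbinol is made as a racemate, so every compound between the fragment coupling and the key step is a pair of C6' epimers on the (3R)-lactone. The key step erases this centre and the pairs converge.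

**Route**

Step 1
Reactants: 1 5-bromoresorcinol
Product: 2 1-bromo-3,5-bis(methoxymethoxy)benzene
Conditions: MOMCl (2.5 equiv), iPr2NEt, CH2Cl2, 0 °C to rt
Reagents that add atoms: chloromethyl methyl ether, COCCl
Why: O-alkylation of both phenols (MOM protection) should be clean, and the acetals withstand the organometallic, fluoride and thermal steps that follow.

Step 2
Reactants: 2 1-bromo-3,5-bis(methoxymethoxy)benzene; 3 (R)-propylene oxide
Product: 5 (R)-1-[3,5-bis(methoxymethoxy)phenyl]propan-2-ol, via arylmagnesium bromide 4 (not isolated)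
Conditions: Mg, THF, 40 °C; then CuI (10 mol %), 3, −30 to 0 °C; H2O quench
Reagents that add atoms: none
Why: Grignard formation followed by CuI-catalysed SN2 opening of the epoxide at its unsubstituted carbon; the stereocentre of the epoxide is not touched and becomes C3 with (R) configuration.

Step 3
Reactants: 5 (R)-1-[3,5-bis(methoxymethoxy)phenyl]propan-2-ol
Product: 6 (R)-1-[2-bromo-3,5-bis(methoxymethoxy)phenyl]propan-2-ol
Conditions: NBS (1.0 equiv), MeCN, −10 to 0 °C
Reagents that add atoms: N-bromosuccinimide, O=C1CCC(=O)N1Br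
Why: Electrophilic aromatic bromination; the two positions ortho to the side chain are equivalent by symmetry and each is para to one ether, while the position between the two ethers is shielded, as is usual for 3,5-dialkoxyalkylbenzenes.

Step 4
Reactants: 6 (R)-1-[2-bromo-3,5-bis(methoxymethoxy)phenyl]propan-2-ol
Product: 7 (R)-6,8-bis(methoxymethoxy)-3-methylisochroman-1-one
Conditions: Pd(OAc)2 (5 mol %), Xantphos (6 mol %), Et3N, CO (1 atm), toluene, 90 °C
Reagents that add atoms: carbon monoxide, [C-]#[O+]
Why: Palladium-catalysed alkoxycarbonylation (oxidative addition, CO insertion, capture of the acyl palladium by the internal secondary hydroxyl) should close the six-membered lactone without touching C3.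

Step 5
Reactants: 7 (R)-6,8-bis(methoxymethoxy)-3-methylisochroman-1-one
Product: 8 (R)-5-bromo-6,8-bis(methoxymethoxy)-3-methylisochroman-1-one
Conditions: NBS (1.05 equiv), MeCN, rt
Reagents that add atoms: N-bromosuccinimide, O=C1CCC(=O)N1Br
Why: Electrophilic bromination should go to C5, which is para to the C8 ether and ortho to the C6 ether, whereas C7 is flanked by both acetals; this is the preference known for 2,4-dialkoxy-6-alkylbenzoates.

Step 6
Reactants: 8 (R)-5-bromo-6,8-bis(methoxymethoxy)-3-methylisochroman-1-one
Product: 9 (R)-5-(hydroxymethyl)-6,8-bis(methoxymethoxy)-3-methylisochroman-1-one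
Conditions: Bu3SnCH2OH (1.5 equiv), Pd(PPh3)4 (10 mol %), 1,4-dioxane, 100 °C
Reagents that add atoms: (tributylstannyl)methanol, CCCC[Sn](CCCC)(CCCC)CO
Why: Stille (Migita–Kosugi) hydroxymethylation of the aryl bromide runs under neutral conditions that leave the lactone and the acetals alone.

Step 7
Reactants: 9 (R)-5-(hydroxymethyl)-6,8-bis(methoxymethoxy)-3-methylisochroman-1-one
Product: 10 (R)-5-(chloromethyl)-6,8-bis(methoxymethoxy)-3-methylisochroman-1-one
Conditions: MsCl, Et3N, LiCl, THF, 0 °C to rt; used at once
Reagents that add atoms: lithium chloride, [Li+].[Cl-]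
Why: Mesylation and chloride displacement at an activated benzylic carbon under basic conditions avoid acid that would endanger the acetals; the electron-rich benzylic chloride is used without storage.

Step 8
Reactants: 11 pent-4-yn-1-ol
Product: 12 pent-4-ynal
Conditions: TEMPO (10 mol %), PhI(OAc)2, CH2Cl2, rt; washed and used as a dried solution
Reagents that add atoms: none
Why: Oxoammonium-mediated oxidation stops at the aldehyde and does not touch the terminal alkyne.

Step 9
Reactants: 12 pent-4-ynal; 13 isopropenylmagnesium bromide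
Product: 14 rac-2-methylhept-1-en-6-yn-3-ol
Conditions: THF, −78 to 0 °C; H2O quench
Reagents that add atoms: none
Why: Grignard 1,2-addition to the aldehyde at low temperature outruns deprotonation of the alkyne; the racemic carbinol is acceptable because this centre is erased in step 16.

Step 10
Reactants: 14 rac-2-methylhept-1-en-6-yn-3-ol
Product: 15 rac-tert-butyl(dimethyl)[(2-methylhept-1-en-6-yn-3-yl)oxy]silane
Conditions: TBSCl, imidazole, DMF, rt
Reagents that add atoms: tert-butyldimethylsilyl chloride, CC(C)(C)[Si](C)(C)Cl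
Why: Standard silylation masks the hydroxyl so that the methylalumination and the coupling run on a non-protic substrate.

Step 11
Reactants: 15 rac-tert-butyl(dimethyl)[(2-methylhept-1-en-6-yn-3-yl)oxy]silane; 10 (R)-5-(chloromethyl)-6,8-bis(methoxymethoxy)-3-methylisochroman-1-one
Product: 17 (3R)-5-[(2E)-6-(tert-butyldimethylsilyloxy)-3,7-dimethylocta-2,7-dien-1-yl]-6,8-bis(methoxymethoxy)-3-methylisochroman-1-one (C6' epimers), via alkenyldimethylalane 16 (not isolated)
Conditions: 15, AlMe3 (2 equiv), Cp2ZrCl2 (0.25 equiv), CH2Cl2, 0 °C to rt; volatiles removed in vacuo; then 10, NiCl2(PPh3)2 (5 mol %) pre-reduced with n-BuLi (10 mol %), THF, 0 °C to rt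
Reagents that add atoms: trimethylaluminium, C[Al](C)C
Why: Negishi zirconium-catalysed methylalumination adds methyl and aluminium syn across the terminal alkyne with aluminium at the terminal carbon and leaves the 1,1-disubstituted olefin alone, and the nickel-catalysed cross-coupling of the alkenylalane with the benzylic chloride forms C1'–C2' with retention, which fixes the (E)-C2'=C3' geometry.

Step 12
Reactants: 17 (3R)-5-[(2E)-6-(tert-butyldimethylsilyloxy)-3,7-dimethylocta-2,7-dien-1-yl]-6,8-bis(methoxymethoxy)-3-methylisochroman-1-one (C6' epimers)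
Product: 18 (3R)-5-[(2E)-6-hydroxy-3,7-dimethylocta-2,7-dien-1-yl]-6,8-bis(methoxymethoxy)-3-methylisochroman-1-one (C6' epimers)
Conditions: TBAF, THF, 0 °C to rt
Reagents that add atoms: none
Why: Fluoride cleaves the secondary silyl ether and leaves the MOM acetals and the hindered aryl lactone intact.

Step 13
Reactants: 19 2-hydroxyisobutyric acid
Product: 21 2-methyl-2-(triethylsilyloxy)propanoic acid, via bis-silyl derivative 20 (not isolated)
Conditions: TESOTf (2.2 equiv), 2,6-lutidine, CH2Cl2, 0 °C; then K2CO3 (cat.), THF/H2O, 0 °C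
Reagents that add atoms: triethylsilyl trifluoromethanesulfonate, CC[Si](CC)(CC)OS(=O)(=O)C(F)(F)F
Why: The silyl triflate silylates the tertiary hydroxyl and the acid, and the far more labile silyl ester is then hydrolysed selectively; the silyl ether is needed because a free C11' hydroxyl would later close onto the ester to give a tetronic acid.

Step 14
Reactants: 21 2-methyl-2-(triethylsilyloxy)propanoic acid; 22 Meldrum's acid (2,2-dimethyl-1,3-dioxane-4,6-dione)
Product: 23 5-[1-hydroxy-2-methyl-2-(triethylsilyloxy)propylidene]-2,2-dimethyl-1,3-dioxane-4,6-dione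
Conditions: DCC, DMAP, CH2Cl2, 0 °C to rt; cold dilute KHSO4 wash
Reagents that add atoms: none
Why: Carbodiimide/DMAP C-acylation of Meldrum's acid (Oikawa–Yonemitsu) gives the acyl Meldrum's acid under conditions mild enough for the tertiary silyl ether.

Step 15
Reactants: 18 (3R)-5-[(2E)-6-hydroxy-3,7-dimethylocta-2,7-dien-1-yl]-6,8-bis(methoxymethoxy)-3-methylisochroman-1-one (C6' epimers); 23 5-[1-hydroxy-2-methyl-2-(triethylsilyloxy)propylidene]-2,2-dimethyl-1,3-dioxane-4,6-dione
Product: 25 (3R)-5-[(2E)-3,7-dimethyl-6-{[4-methyl-3-oxo-4-(triethylsilyloxy)pentanoyl]oxy}octa-2,7-dien-1-yl]-6,8-bis(methoxymethoxy)-3-methylisochroman-1-one (C6' epimers), via acylketene 24 (not isolated)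
Conditions: 23 (1.5 equiv), toluene, 85 °C
Reagents that add atoms: none
Why: Thermolysis of the acyl Meldrum's acid releases acetone and CO2 to give an acylketene that the secondary allylic alcohol traps as its β-keto ester; at this temperature the [3,3] shift of the product should not yet start.

Step 16
Reactants: 25 (3R)-5-[(2E)-3,7-dimethyl-6-{[4-methyl-3-oxo-4-(triethylsilyloxy)pentanoyl]oxy}octa-2,7-dien-1-yl]-6,8-bis(methoxymethoxy)-3-methylisochroman-1-one (C6' epimers)
Product: 27 (3R)-5-[(2E,6E)-3,7,11-trimethyl-10-oxo-11-(triethylsilyloxy)dodeca-2,6-dien-1-yl]-6,8-bis(methoxymethoxy)-3-methylisochroman-1-one, via beta-keto acid 26 (not isolated)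
Conditions: degassed 1,2-dichlorobenzene (dilute), 175 °C, Ar
Reagents that add atoms: none
Why: Carroll rearrangement: the ester reacts through its enol (ketene hemiacetal) tautomer, whose C=C and the C7'=C8' isopropenyl unit pass through a chair six-membered transition state in which C6'–O breaks as C8'–C9' forms, and the β-keto acid 26 then loses CO2 through its cyclic hydrogen-bonded form. The closest known reaction type is the thermal decarboxylative Claisen rearrangement of allyl acetoacetates used for geranylacetone-type terpenoid ketones. No ring is closed. No stereocentre remains from the step: the racemic C6' centre becomes the olefin and the transient C9' centre of 26 disappears on decarboxylation, so both epimers of 25 converge on one product. The selectivity needed is the (E) geometry at C6'=C7'; the C5' chain should sit equatorial on the carbinol carbon because in the axial position it would clash 1,3-diaxially with the enol hydroxyl on the ketene-hemiacetal carbon, the same control that makes ester-type Claisen rearrangements of 2-methylalk-1-en-3-ols (E)-selective. Only the C6' ester has an allyl unit within reach of the enol, the acyl part can enolise at one position only (C11' is quaternary), and the temperature stays below that needed for a Cope rearrangement of the C2'/C6' 1,5-diene.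

Step 17
Reactants: 27 (3R)-5-[(2E,6E)-3,7,11-trimethyl-10-oxo-11-(triethylsilyloxy)dodeca-2,6-dien-1-yl]-6,8-bis(methoxymethoxy)-3-methylisochroman-1-one
Product: 28 (3R)-5-[(2E,6E,10S)-10-hydroxy-3,7,11-trimethyl-11-(triethylsilyloxy)dodeca-2,6-dien-1-yl]-6,8-bis(methoxymethoxy)-3-methylisochroman-1-one
Conditions: (R)-2-methyl-CBS-oxazaborolidine (0.5 equiv), catecholborane (2 equiv), toluene, −60 to −30 °C; aqueous NaHCO3 work-up
Reagents that add atoms: none
Why: Corey–Bakshi–Shibata reduction: the ketone binds to the oxazaborolidine with the bulky C(Me)2OSiEt3 group away from the catalyst and hydride is delivered to one face, and with the (R)-catalyst the model established for tert-alkyl ketones predicts the (10'S) carbinol; catecholborane should leave the trisubstituted olefins and the lactone untouched, and the distant C3 centre has no influence.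

Step 18
Reactants: 28 (3R)-5-[(2E,6E,10S)-10-hydroxy-3,7,11-trimethyl-11-(triethylsilyloxy)dodeca-2,6-dien-1-yl]-6,8-bis(methoxymethoxy)-3-methylisochroman-1-one
Product: 29 (10'S)-verruculide B, (3R)-5-[(2E,6E,10S)-10,11-dihydroxy-3,7,11-trimethyldodeca-2,6-dien-1-yl]-6,8-dihydroxy-3-methylisochroman-1-one
Conditions: HCl (1 M, from AcCl) in MeOH/THF, 0 °C to rt
Reagents that add atoms: none
Why: Acid-catalysed methanolysis removes the triethylsilyl ether and both MOM acetals (the C8 acetal is activated by the neighbouring lactone carbonyl); dilute acid at or below room temperature should leave the olefins, the diol and both stereocentres unchanged.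

**Compound list**

1 | 5-bromoresorcinol | Oc1cc(O)cc(Br)c1 | starting material
2 | 1-bromo-3,5-bis(methoxymethoxy)benzene | COCOc1cc(OCOC)cc(Br)c1 | intermediate
3 | (R)-propylene oxide | C[C@@H]1CO1 | starting material
4 | [3,5-bis(methoxymethoxy)phenyl]magnesium bromide (not isolated) | COCOc1cc(OCOC)cc([Mg]Br)c1 | intermediate
5 | (R)-1-[3,5-bis(methoxymethoxy)phenyl]propan-2-ol | C[C@@H](O)Cc1cc(OCOC)cc(OCOC)c1 | intermediate
6 | (R)-1-[2-bromo-3,5-bis(methoxymethoxy)phenyl]propan-2-ol | C[C@@H](O)Cc1cc(OCOC)cc(OCOC)c1Br | intermediate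
7 | (R)-6,8-bis(methoxymethoxy)-3-methylisochroman-1-one | C[C@@H]1Cc2cc(OCOC)cc(OCOC)c2C(=O)O1 | intermediate
8 | (R)-5-bromo-6,8-bis(methoxymethoxy)-3-methylisochroman-1-one | C[C@@H]1Cc2c(Br)c(OCOC)cc(OCOC)c2C(=O)O1 | intermediate
9 | (R)-5-(hydroxymethyl)-6,8-bis(methoxymethoxy)-3-methylisochroman-1-one | C[C@@H]1Cc2c(CO)c(OCOC)cc(OCOC)c2C(=O)O1 | intermediate
10 | (R)-5-(chloromethyl)-6,8-bis(methoxymethoxy)-3-methylisochroman-1-one | C[C@@H]1Cc2c(CCl)c(OCOC)cc(OCOC)c2C(=O)O1 | intermediate
11 | pent-4-yn-1-ol | C#CCCCO | starting material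
12 | pent-4-ynal | C#CCCC=O | intermediate
13 | isopropenylmagnesium bromide | CC(=C)[Mg]Br | starting material
14 | rac-2-methylhept-1-en-6-yn-3-ol | C#CCCC(O)C(C)=C | intermediate
15 | rac-tert-butyl(dimethyl)[(2-methylhept-1-en-6-yn-3-yl)oxy]silane | C#CCCC(O[Si](C)(C)C(C)(C)C)C(C)=C | intermediate
16 | (E)-alkenyldimethylalane from methylalumination of 15 (not isolated) | C[Al](C)/C=C(\C)CCC(O[Si](C)(C)C(C)(C)C)C(C)=C | intermediate
17 | (3R)-5-[(2E)-6-(tert-butyldimethylsilyloxy)-3,7-dimethylocta-2,7-dien-1-yl]-6,8-bis(methoxymethoxy)-3-methylisochroman-1-one (C6' epimers) | C[C@@H]1Cc2c(C/C=C(\C)CCC(O[Si](C)(C)C(C)(C)C)C(C)=C)c(OCOC)cc(OCOC)c2C(=O)O1 | intermediate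
18 | (3R)-5-[(2E)-6-hydroxy-3,7-dimethylocta-2,7-dien-1-yl]-6,8-bis(methoxymethoxy)-3-methylisochroman-1-one (C6' epimers) | C[C@@H]1Cc2c(C/C=C(\C)CCC(O)C(C)=C)c(OCOC)cc(OCOC)c2C(=O)O1 | intermediate
19 | 2-hydroxyisobutyric acid | CC(C)(O)C(=O)O | starting material
20 | triethylsilyl 2-methyl-2-(triethylsilyloxy)propanoate (not isolated) | CC[Si](CC)(CC)OC(=O)C(C)(C)O[Si](CC)(CC)CC | intermediate
21 | 2-methyl-2-(triethylsilyloxy)propanoic acid | CC[Si](CC)(CC)OC(C)(C)C(=O)O | intermediate
22 | Meldrum's acid (2,2-dimethyl-1,3-dioxane-4,6-dione) | CC1(C)OC(=O)CC(=O)O1 | starting material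
23 | 5-[1-hydroxy-2-methyl-2-(triethylsilyloxy)propylidene]-2,2-dimethyl-1,3-dioxane-4,6-dione | CC[Si](CC)(CC)OC(C)(C)C(O)=C1C(=O)OC(C)(C)OC1=O | intermediate
24 | 4-methyl-4-(triethylsilyloxy)pent-1-ene-1,3-dione, the acylketene (not isolated) | CC[Si](CC)(CC)OC(C)(C)C(=O)C=C=O | intermediate
25 | (3R)-5-[(2E)-3,7-dimethyl-6-{[4-methyl-3-oxo-4-(triethylsilyloxy)pentanoyl]oxy}octa-2,7-dien-1-yl]-6,8-bis(methoxymethoxy)-3-methylisochroman-1-one (C6' epimers) | C[C@@H]1Cc2c(C/C=C(\C)CCC(OC(=O)CC(=O)C(C)(C)O[Si](CC)(CC)CC)C(C)=C)c(OCOC)cc(OCOC)c2C(=O)O1 | intermediate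
26 | C9' carboxylic acid of 27, the β-keto acid (C9' epimers, not isolated) | C[C@@H]1Cc2c(C/C=C(\C)CC/C=C(\C)CC(C(=O)O)C(=O)C(C)(C)O[Si](CC)(CC)CC)c(OCOC)cc(OCOC)c2C(=O)O1 | intermediate
27 | (3R)-5-[(2E,6E)-3,7,11-trimethyl-10-oxo-11-(triethylsilyloxy)dodeca-2,6-dien-1-yl]-6,8-bis(methoxymethoxy)-3-methylisochroman-1-one | C[C@@H]1Cc2c(C/C=C(\C)CC/C=C(\C)CCC(=O)C(C)(C)O[Si](CC)(CC)CC)c(OCOC)cc(OCOC)c2C(=O)O1 | intermediate
28 | (3R)-5-[(2E,6E,10S)-10-hydroxy-3,7,11-trimethyl-11-(triethylsilyloxy)dodeca-2,6-dien-1-yl]-6,8-bis(methoxymethoxy)-3-methylisochroman-1-one | C[C@@H]1Cc2c(C/C=C(\C)CC/C=C(\C)CC[C@H](O)C(C)(C)O[Si](CC)(CC)CC)c(OCOC)cc(OCOC)c2C(=O)O1 | intermediate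
29 | (10'S)-verruculide B | C/C(=C\Cc1c(O)cc(O)c2c1C[C@@H](C)OC2=O)CC/C=C(\C)CC[C@H](O)C(C)(C)O | target

**Step count**

Total: 18 steps. Longest linear sequence: 13 steps (steps 1–7, 11, 12, 15, 16, 17, 18, from 5-bromoresorcinol).

**Steps most likely to fail, with fallbacks**

Step 16 (key step). At the temperature the [3,3] shift needs, the β-keto ester may fragment back to acylketene and alcohol, the skipped polyene may degrade, and leakage through a boat transition state would erode the (E) geometry. The fallback sets out from 18 and comes back at 27 by a ketal-type Claisen rearrangement that needs neither the β-keto ester nor a decarboxylation. 1-Methoxyvinyllithium (methyl vinyl ether, t-BuLi, THF) is added to acetone to give 3-methoxy-2-methylbut-3-en-2-ol F1, which is silylated (TESCl, imidazole, DMAP) to triethyl[(3-methoxy-2-methylbut-3-en-2-yl)oxy]silane F2. Heating 18 with an excess of F2 and a trace of propionic acid in toluene at 110–130 °C, with removal of methanol, should exchange the enol ether onto the C6' oxygen to give the C6' 1-[2-(triethylsilyloxy)propan-2-yl]vinyl ether of 18 F3. F3 should rearrange in the same flask through the analogous chair, with the bulky group on the vinyl ether carbon enforcing the equatorial C5' chain, to ketone 27.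

Step 18. Once the C6 phenol is free, protic acid may add it across the C2'=C3' olefin (chroman formation), or ionise the tertiary C11' carbinol, before the less activated C6 acetal is fully cleaved. The fallback sets out from 28 and comes back at 29 without protic acid. TESOTf and 2,2'-bipyridyl in CH2Cl2 at 0 °C should convert the two aryl MOM ethers into aryl silyl ethers by silyl transfer (the methoxymethyl groups leave on the pyridine nitrogen) and silylate the C10' hydroxyl, giving the 6,8,10',11'-tetrakis(triethylsilyl) ether F4. Buffered fluoride (TBAF/AcOH, THF, 0 °C) then removes all four silyl groups to give 29.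

Step 11. Residual trimethylaluminium may transfer methyl instead of the alkenyl group, the Lewis-acidic alane may attack the acetals or the lactone, and the electron-rich benzylic chloride may decompose before it couples. The fallback sets out from 16 (made from 15 as in step 11) and from 10, and comes back at 17 with the polarity reversed. Alane 16 is quenched with I2 (THF, −30 °C) to give tert-butyl{[(6E)-7-iodo-2,6-dimethylhepta-1,6-dien-3-yl]oxy}dimethylsilane F5. Chloride 10 is treated with Zn dust and LiCl (THF, rt) to give the benzylic zinc chloride F6. A Negishi coupling of F5 and F6 (Pd(PPh3)4, THF, rt) should give 17 with retention of the (E) geometry, and the lactone never meets an aluminium reagent.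

**Further compounds**

F1 | step 16 | 3-methoxy-2-methylbut-3-en-2-ol | C=C(OC)C(C)(C)O
F2 | step 16 | triethyl[(3-methoxy-2-methylbut-3-en-2-yl)oxy]silane | C=C(OC)C(C)(C)O[Si](CC)(CC)CC
F3 | step 16 | C6' 1-[2-(triethylsilyloxy)propan-2-yl]vinyl ether of 18 (C6' epimers) | C[C@@H]1Cc2c(C/C=C(\C)CCC(OC(=C)C(C)(C)O[Si](CC)(CC)CC)C(C)=C)c(OCOC)cc(OCOC)c2C(=O)O1
F4 | step 18 | 6,8,10',11'-tetrakis(triethylsilyl) ether of (10'S)-verruculide B | C[C@@H]1Cc2c(C/C=C(\C)CC/C=C(\C)CC[C@H](O[Si](CC)(CC)CC)C(C)(C)O[Si](CC)(CC)CC)c(O[Si](CC)(CC)CC)cc(O[Si](CC)(CC)CC)c2C(=O)O1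
F5 | step 11 | tert-butyl{[(6E)-7-iodo-2,6-dimethylhepta-1,6-dien-3-yl]oxy}dimethylsilane (racemic) | I/C=C(\C)CCC(O[Si](C)(C)C(C)(C)C)C(C)=C
F6 | step 11 | {[(3R)-6,8-bis(methoxymethoxy)-3-methyl-1-oxoisochroman-5-yl]methyl}zinc chloride | C[C@@H]1Cc2c(C[Zn]Cl)c(OCOC)cc(OCOC)c2C(=O)O1
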